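**Plan**

- Numbering: oxolane C2 = C7 (bears the 3-hydroxy-4,5-dimethoxyphenyl ring), C3 = C8, C4 = C8′, C5 = C7′ (bears the 3,4,5-trimethoxyphenyl ring). The target is the 7,8-trans-8,8′-cis-7′,8′-trans isomer, (2S,3S,4R,5R).
- Retrosynthesis: the C7′–aryl bond is cut first (arylzinc plus anomeric sulfone), then the ring oxygen is removed from between C7 and C7′ (Baeyer–Villiger in reverse), then the cyclobutanone is cut at C7–C8 and C7′–C8′ into an arylketeniminium ion and cis-2-butene.
- Feature used: the four ring carbons C7, C8, C8′, C7′ are a latent cyclobutanone. The cis-dimethyl pair C8/C8′ is cis-2-butene, and C7/C7′ are the two carbons of an arylketene equivalent.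
- Forward: aldehyde to arylacetamide (4 steps); the (2+2) step closes the four-membered ring; oxygen insertion makes the five-membered lactone; lactol, sulfone, aryl transfer and debenzylation finish.
- Stereochemistry: cis C8/C8′ from the alkene geometry; absolute sense from trans-2,5-dimethylpyrrolidine on the keteniminium nitrogen; C7 trans to the C8 methyl by auxiliary control plus α-equilibration, retained in the oxygen insertion; C7′ by aryl delivery anti to both methyl groups.

Key step: step 5

Assumption: the auxiliary is taken to act through minimisation of allylic strain in the cyclobutaniminium ion; the enantiomer of the amine that furnishes the (2S,3S,4R)-cyclobutanone is the one used.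

**Route**

Step 1
Reactants: 1 3-hydroxy-4,5-dimethoxybenzaldehyde
Product: 2 3-(benzyloxy)-4,5-dimethoxybenzaldehyde
Conditions: BnBr, K2CO3, DMF, rt
Reagents that add atoms: benzyl bromide, BrCc1ccccc1
Why: Williamson etherification: the phenoxide generated by K2CO3 displaces bromide from benzyl bromide, and the resulting aryl benzyl ether should tolerate every later reagent until the final hydrogenolysis.

Step 2
Reactants: 2 3-(benzyloxy)-4,5-dimethoxybenzaldehyde
Product: 4 [3-(benzyloxy)-4,5-dimethoxyphenyl]acetonitrile, via N-(2-aryl-1-tosylvinyl)formamide 3 (not isolated)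
Conditions: TosMIC, t-BuOK, DME, −50 °C; then MeOH, reflux
Reagents that add atoms: p-toluenesulfonylmethyl isocyanide (TosMIC), Cc1ccc(cc1)S(=O)(=O)C[N+]#[C-]
Why: van Leusen reductive cyanation of an aldehyde: the TosMIC anion adds to the carbonyl group, the oxazoline adduct is opened by the second equivalent of base to formamide 3, and methanolysis removes the formyl group and expels sulfinate to leave the nitrile with one more carbon; the cold aprotic first stage keeps the adduct from aromatising to an oxazole.

Step 3
Reactants: 4 [3-(benzyloxy)-4,5-dimethoxyphenyl]acetonitrile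
Product: 5 [3-(benzyloxy)-4,5-dimethoxyphenyl]acetic acid
Conditions: KOH, EtOH/H2O, reflux; then aq HCl
Reagents that add atoms: potassium hydroxide, [K+].[OH-]; water, O
Why: Alkaline hydrolysis of a nitrile through the primary amide to the carboxylate, conditions that the aryl methyl ethers and the benzyl ether survive.

Step 4
Reactants: 5 [3-(benzyloxy)-4,5-dimethoxyphenyl]acetic acid; 6 trans-2,5-dimethylpyrrolidine (enantiomer chosen for the configuration of 12)
Product: 8 2-[3-(benzyloxy)-4,5-dimethoxyphenyl]-1-(trans-2,5-dimethylpyrrolidin-1-yl)ethan-1-one, via arylacetyl chloride 7 (not isolated)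
Conditions: (COCl)2, cat. DMF, CH2Cl2, 0 °C → rt; then 6, Et3N, CH2Cl2, 0 °C → rt
Reagents that add atoms: none
Why: Amide formation through the acyl chloride, the dependable way to acylate an α,α′-branched secondary amine; the stereocentres of the amine are not involved.

Step 5
Reactants: 8 2-[3-(benzyloxy)-4,5-dimethoxyphenyl]-1-(trans-2,5-dimethylpyrrolidin-1-yl)ethan-1-one; 9 cis-2-butene
Product: 12 (2S,3S,4R)-2-[3-(benzyloxy)-4,5-dimethoxyphenyl]-3,4-dimethylcyclobutan-1-one, via keteniminium triflate 10 (not isolated), via cyclobutaniminium triflate 11 (not isolated)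
Conditions: Tf2O, 2,4,6-collidine, 9 (excess), ClCH2CH2Cl, −25 → 70 °C, sealed tube; then aq NaHCO3, CH2Cl2, rt
Reagents that add atoms: water, O
Why: Triflic anhydride O-sulfonylates the amide and collidine removes the benzylic proton to give keteniminium triflate 10, whose sp carbon (the future C7′) is attacked by the butene π bond to give a bridged cation that collapses onto the enamine β-carbon (the future C7) faster than the C8–C8′ bond can rotate; hydrolysis of cyclobutaniminium salt 11 then releases ketone 12 and the auxiliary. The closest known reaction type is the keteniminium–alkene (2+2) cycloaddition, established for aldoketeniminium salts with unactivated cis-alkenes and for amides of C2-symmetric 2,5-dimethylpyrrolidine. The cyclobutane closes by 4-exo attack of the enamine carbon on the cationic alkene carbon, with C7′–C8′ forming first and C7–C8 second. The cis relation of C8 and C8′ is inherited from the alkene because the addition is suprafacial, and their absolute configuration comes from the auxiliary, since the ring methyl next to the C=N+ carbon must lie anti to the N–CH(CH3) group on its side (allylic 1,3-strain). C7 is controlled twice: the second N–CH(CH3) group, on the opposite face, pushes the aryl group anti to itself, and the acidic benzylic α-hydrogen allows equilibration to the isomer with aryl trans to the C8 methyl. The step needs the ion to prefer the alkene over its own electron-rich arene, which excess butene and slow addition of the anhydride should secure, and it needs the non-benzylic α-centre not to enolise, which the strain of a cyclobutene enamine and the bicarbonate hydrolysis should secure.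

Step 6
Reactants: 12 (2S,3S,4R)-2-[3-(benzyloxy)-4,5-dimethoxyphenyl]-3,4-dimethylcyclobutan-1-one
Product: 13 (3R,4S,5S)-5-[3-(benzyloxy)-4,5-dimethoxyphenyl]-3,4-dimethyloxolan-2-one
Conditions: mCPBA, NaHCO3, CH2Cl2, 0 °C → rt
Reagents that add atoms: 3-chloroperoxybenzoic acid (mCPBA), OOC(=O)c1cccc(Cl)c1
Why: Baeyer–Villiger oxidation: in the Criegee adduct of the strained ketone the aryl-bearing secondary benzylic carbon, the better cation-stabilising group, should migrate in preference to the methyl-bearing one and does so with retention, so oxygen enters between C7 and the carbonyl carbon and C7 keeps its configuration.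

Step 7
Reactants: 13 (3R,4S,5S)-5-[3-(benzyloxy)-4,5-dimethoxyphenyl]-3,4-dimethyloxolan-2-one
Product: 14 (3R,4S,5S)-5-[3-(benzyloxy)-4,5-dimethoxyphenyl]-3,4-dimethyloxolan-2-ol (mixture of anomers)
Conditions: i-Bu2AlH, CH2Cl2, −78 °C; aq KNaC4H4O6 (potassium sodium tartrate)
Reagents that add atoms: none
Why: Partial reduction of a γ-lactone by i-Bu2AlH at −78 °C, where the aluminium hemiacetal is stable until work-up; the new anomeric centre is inconsequential because it is planarised in step 9.

Step 8
Reactants: 14 (3R,4S,5S)-5-[3-(benzyloxy)-4,5-dimethoxyphenyl]-3,4-dimethyloxolan-2-ol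
Product: 15 (3R,4S,5S)-2-(benzenesulfonyl)-5-[3-(benzyloxy)-4,5-dimethoxyphenyl]-3,4-dimethyloxolane (mixture of anomers)
Conditions: PhSO2H, CaCl2, CH2Cl2, rt
Reagents that add atoms: benzenesulfinic acid, O=S(O)c1ccccc1
Why: Anomeric sulfone formation: the lactol ionises under the mildly acidic sulfinic acid to the oxocarbenium ion, which is captured at sulfur while CaCl2 binds the water; either anomer serves.

Step 9
Reactants: 15 (3R,4S,5S)-2-(benzenesulfonyl)-5-[3-(benzyloxy)-4,5-dimethoxyphenyl]-3,4-dimethyloxolane; 16 5-bromo-1,2,3-trimethoxybenzene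
Product: 19 (2S,3S,4R,5R)-2-[3-(benzyloxy)-4,5-dimethoxyphenyl]-3,4-dimethyl-5-(3,4,5-trimethoxyphenyl)oxolane, via (3,4,5-trimethoxyphenyl)magnesium bromide 17 (not isolated), via (3,4,5-trimethoxyphenyl)zinc bromide 18 (not isolated)
Conditions: 16, Mg, THF, reflux; ZnBr2, THF, 0 °C → rt; then 15, THF, rt
Reagents that add atoms: none
Why: Substitution of an anomeric sulfone by an arylzinc reagent: ZnBr2-assisted loss of sulfinate gives the C7′ oxocarbenium ion, and the aryl group should be delivered to the ring face opposite the two cis methyl groups (inside attack on the envelope that keeps the C8 methyl pseudoequatorial), which makes C7′ R with the aryl group trans to the C8′ methyl, the arrangement that is also the most stable one.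

Step 10
Reactants: 19 (2S,3S,4R,5R)-2-[3-(benzyloxy)-4,5-dimethoxyphenyl]-3,4-dimethyl-5-(3,4,5-trimethoxyphenyl)oxolane
Product: 20 5-[(2S,3S,4R,5R)-3,4-dimethyl-5-(3,4,5-trimethoxyphenyl)oxolan-2-yl]-2,3-dimethoxyphenol
Conditions: H2 (1 atm), 10% Pd/C, EtOAc, rt
Reagents that add atoms: none
Why: Hydrogenolysis of the aryl benzyl ether over Pd/C, which is much faster than cleavage of the two ring benzylic C–O bonds at ambient pressure, so the reaction is stopped after uptake of one equivalent of H2 and no stereocentre is touched.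

**Compound list**

1 | 3-hydroxy-4,5-dimethoxybenzaldehyde | COc1cc(C=O)cc(O)c1OC | starting material
2 | 3-(benzyloxy)-4,5-dimethoxybenzaldehyde | COc1cc(C=O)cc(OCc2ccccc2)c1OC | intermediate
3 | N-{2-[3-(benzyloxy)-4,5-dimethoxyphenyl]-1-(4-methylbenzenesulfonyl)ethenyl}formamide (formed as its potassium salt) | O=CNC(=Cc1cc(OC)c(OC)c(OCc2ccccc2)c1)S(=O)(=O)c1ccc(C)cc1 | intermediate
4 | [3-(benzyloxy)-4,5-dimethoxyphenyl]acetonitrile | COc1cc(CC#N)cc(OCc2ccccc2)c1OC | intermediate
5 | [3-(benzyloxy)-4,5-dimethoxyphenyl]acetic acid | COc1cc(CC(=O)O)cc(OCc2ccccc2)c1OC | intermediate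
6 | trans-2,5-dimethylpyrrolidine (one enantiomer; pyrrolidine stereocentres left unspecified in the SMILES of 6, 8, 10 and 11) | CC1CCC(C)N1 | starting material
7 | [3-(benzyloxy)-4,5-dimethoxyphenyl]acetyl chloride | COc1cc(CC(=O)Cl)cc(OCc2ccccc2)c1OC | intermediate
8 | 2-[3-(benzyloxy)-4,5-dimethoxyphenyl]-1-(trans-2,5-dimethylpyrrolidin-1-yl)ethan-1-one | COc1cc(CC(=O)N2C(C)CCC2C)cc(OCc3ccccc3)c1OC | intermediate
9 | cis-2-butene | C/C=C\C | starting material
10 | 1-{2-[3-(benzyloxy)-4,5-dimethoxyphenyl]ethenylidene}-trans-2,5-dimethylpyrrolidin-1-ium trifluoromethanesulfonate | COc1cc(C=C=[N+]2C(C)CCC2C)cc(OCc3ccccc3)c1OC.[O-]S(=O)(=O)C(F)(F)F | intermediate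
11 | 1-{(2S,3S,4R)-2-[3-(benzyloxy)-4,5-dimethoxyphenyl]-3,4-dimethylcyclobutylidene}-trans-2,5-dimethylpyrrolidin-1-ium trifluoromethanesulfonate | COc1cc([C@H]2C(=[N+]3C(C)CCC3C)[C@H](C)[C@@H]2C)cc(OCc4ccccc4)c1OC.[O-]S(=O)(=O)C(F)(F)F | intermediate
12 | (2S,3S,4R)-2-[3-(benzyloxy)-4,5-dimethoxyphenyl]-3,4-dimethylcyclobutan-1-one (methyls cis, aryl trans to the C3 methyl) | COc1cc([C@H]2C(=O)[C@H](C)[C@@H]2C)cc(OCc3ccccc3)c1OC | intermediate
13 | (3R,4S,5S)-5-[3-(benzyloxy)-4,5-dimethoxyphenyl]-3,4-dimethyloxolan-2-one | COc1cc([C@H]2OC(=O)[C@H](C)[C@@H]2C)cc(OCc3ccccc3)c1OC | intermediate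
14 | (3R,4S,5S)-5-[3-(benzyloxy)-4,5-dimethoxyphenyl]-3,4-dimethyloxolan-2-ol, anomeric mixture | COc1cc([C@H]2OC(O)[C@H](C)[C@@H]2C)cc(OCc3ccccc3)c1OC | intermediate
15 | (3R,4S,5S)-2-(benzenesulfonyl)-5-[3-(benzyloxy)-4,5-dimethoxyphenyl]-3,4-dimethyloxolane, anomeric mixture | COc1cc([C@H]2OC(S(=O)(=O)c3ccccc3)[C@H](C)[C@@H]2C)cc(OCc4ccccc4)c1OC | intermediate
16 | 5-bromo-1,2,3-trimethoxybenzene | COc1cc(Br)cc(OC)c1OC | starting material
17 | (3,4,5-trimethoxyphenyl)magnesium bromide | COc1cc([Mg]Br)cc(OC)c1OC | intermediate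
18 | (3,4,5-trimethoxyphenyl)zinc bromide | COc1cc([Zn]Br)cc(OC)c1OC | intermediate
19 | (2S,3S,4R,5R)-2-[3-(benzyloxy)-4,5-dimethoxyphenyl]-3,4-dimethyl-5-(3,4,5-trimethoxyphenyl)oxolane | COc1cc([C@H]2O[C@@H](c3cc(OC)c(OC)c(OC)c3)[C@H](C)[C@@H]2C)cc(OCc4ccccc4)c1OC | intermediate
20 | 5-[(2S,3S,4R,5R)-3,4-dimethyl-5-(3,4,5-trimethoxyphenyl)oxolan-2-yl]-2,3-dimethoxyphenol | COc1cc([C@H]2O[C@@H](c3cc(OC)c(OC)c(OC)c3)[C@H](C)[C@@H]2C)cc(O)c1OC | target

**Step count and risks**

Total steps: 10. Longest linear sequence: 10 steps (1 to 20); 6, 9 and 16 are bought and enter in steps 4, 5 and 9.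

Steps most likely to fail:

Step 5. The keteniminium ion may be intercepted by its own electron-rich arene, or condense with unreacted amide, before the unactivated, volatile alkene adds. The bulky auxiliary may also discriminate poorly between the two orientations of the butene; equilibration at the aryl-bearing carbon then turns a diastereomer problem into loss of enantiomeric purity. Fallback: setting out from acid 5, the acid chloride is quenched with Me2NH to give 2-[3-(benzyloxy)-4,5-dimethoxyphenyl]-N,N-dimethylacetamide F1, whose unhindered keteniminium ion is the more reactive partner. The same Tf2O/collidine cycloaddition with 9 and bicarbonate hydrolysis should give rac-2-[3-(benzyloxy)-4,5-dimethoxyphenyl]-3,4-dimethylcyclobutan-1-one F2 (methyls cis, aryl trans). This is resolved by preparative chromatography on a chiral stationary phase; the (2S,3S,4R) enantiomer is 12, where the route is rejoined. Absolute configuration then comes from resolution and not from the auxiliary.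

Step 9. Aryl transfer may lose facial selectivity, or the oxocarbenium ion may shed the C8′ proton to give the 2,3-dihydrofuran, which wastes material and on reprotonation scrambles C8′. Fallback: setting out from lactol 14, an excess of Grignard reagent 17 (THF, 0 °C) opens the lactol and should give (1S,2S,3R,4RS)-1-[3-(benzyloxy)-4,5-dimethoxyphenyl]-2,3-dimethyl-4-(3,4,5-trimethoxyphenyl)butane-1,4-diol F3 as a mixture at the new carbinol. Brief treatment with BF3·OEt2 in CH2Cl2 at 0 °C ionises a benzylic C–O bond and closes the oxolane reversibly. Both aryl groups should then settle trans to their neighbouring methyl groups under thermodynamic control, while the methyl-bearing centres, which fix the enantiomer, are untouched; the product is 19. Exposure is kept short because the same cation can alkylate the other arene to an aryltetralin.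

Step 6. The methyl-bearing α-carbon may compete in the migration and give the regioisomeric lactone, and the peracid may attack the trialkoxyarene. Fallback: setting out from 12, soft enolisation towards the benzylic side (TBSOTf, Et3N, CH2Cl2, 0 °C) should give tert-butyl{[(3S,4R)-2-aryl-3,4-dimethylcyclobut-1-en-1-yl]oxy}dimethylsilane F4. Ozonolysis (O3, CH2Cl2, −78 °C; Me2S) cleaves the ring at the C7–C7′ bond to (2R,3S)-4-aryl-2,3-dimethyl-4-oxobutanoic acid F5, and TMSCHN2 gives methyl (2R,3S)-4-aryl-2,3-dimethyl-4-oxobutanoate F6. Corey–Bakshi–Shibata reduction with 2-methyl-CBS-oxazaborolidine (the antipode that gives the 4S alcohol) and BH3·SMe2 sets C7 under reagent control as methyl (2R,3S,4S)-4-aryl-4-hydroxy-2,3-dimethylbutanoate F7, which lactonises with catalytic TsOH to 13. The position of the oxygen is then fixed by the enol double bond and not by migratory aptitude; the keto acid is kept away from base so that the methyl-bearing centre next to the ketone does not epimerise.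

**Further compounds**

F1 | step 5 | 2-[3-(benzyloxy)-4,5-dimethoxyphenyl]-N,N-dimethylacetamide | COc1cc(CC(=O)N(C)C)cc(OCc2ccccc2)c1OC
F2 | step 5 | rac-(2S*,3S*,4R*)-2-[3-(benzyloxy)-4,5-dimethoxyphenyl]-3,4-dimethylcyclobutan-1-one | COc1cc([C@H]2C(=O)[C@H](C)[C@@H]2C)cc(OCc3ccccc3)c1OC.COc1cc([C@@H]2C(=O)[C@@H](C)[C@H]2C)cc(OCc3ccccc3)c1OC
F3 | step 9 | (1S,2S,3R,4RS)-1-[3-(benzyloxy)-4,5-dimethoxyphenyl]-2,3-dimethyl-4-(3,4,5-trimethoxyphenyl)butane-1,4-diol | COc1cc([C@@H](O)[C@@H](C)[C@@H](C)C(O)c2cc(OC)c(OC)c(OC)c2)cc(OCc3ccccc3)c1OC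
F4 | step 6 | tert-butyl({(3S,4R)-2-[3-(benzyloxy)-4,5-dimethoxyphenyl]-3,4-dimethylcyclobut-1-en-1-yl}oxy)dimethylsilane | COc1cc(C2=C(O[Si](C)(C)C(C)(C)C)[C@H](C)[C@@H]2C)cc(OCc3ccccc3)c1OC
F5 | step 6 | (2R,3S)-4-[3-(benzyloxy)-4,5-dimethoxyphenyl]-2,3-dimethyl-4-oxobutanoic acid | COc1cc(C(=O)[C@@H](C)[C@@H](C)C(=O)O)cc(OCc2ccccc2)c1OC
F6 | step 6 | methyl (2R,3S)-4-[3-(benzyloxy)-4,5-dimethoxyphenyl]-2,3-dimethyl-4-oxobutanoate | COc1cc(C(=O)[C@@H](C)[C@@H](C)C(=O)OC)cc(OCc2ccccc2)c1OC
F7 | step 6 | methyl (2R,3S,4S)-4-[3-(benzyloxy)-4,5-dimethoxyphenyl]-4-hydroxy-2,3-dimethylbutanoate | COc1cc([C@@H](O)[C@@H](C)[C@@H](C)C(=O)OC)cc(OCc2ccccc2)c1OC
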